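**Retrosynthetic overview**

1. Numbering: lactone O1–C2(=O)–C3–C4–C5; C6 is the exocyclic alkene carbon on C3 and carries ring A (3-hydroxy-4,5-dimethoxyphenyl); C7 is the benzylic CH2 on C4 and carries ring B (4-hydroxy-3-methoxyphenyl); C4 is R and C3=C6 is E.
2. The route rests on the C5–O1 bond, a primary alkyl C–O bond whose carbon lies γ to the C2 carboxyl. C5 is therefore carried as the methyl group on C4 of the open-chain (E)-acid 14 and is oxidised last, with the carboxylate as directing group, to close the lactone (14 → 15); acetate methanolysis then gives 16.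
3. C3=C6 comes from aldol addition of the enolate of ester 5 to the ring A aldehyde 7 and E1cB dehydration; hydrolysis with desilylation and re-protection as acetates give 14.
4. The only stereocentre, C4, is set by copper-catalysed enantioselective methyl addition to enoate 4, made by cross-metathesis of silylated eugenol 2 with methyl acrylate 3.
5. Ring order: rings A and B are bought; the lactone is the only ring formed (step 9).

Key step: step 9

Assumption: step 3 is written with (R)-Tol-BINAP on the assumption that this antipode gives the 3R ester; the sense must be checked on the first run (chiral HPLC, rotation), and if it is opposite, (S)-Tol-BINAP is used with nothing else changed. TBS = tert-butyldimethylsilyl.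

**Route**

Step 1
Reactants: 1 eugenol
Product: 2 tert-butyl(4-allyl-2-methoxyphenoxy)dimethylsilane
Conditions: TBSCl, imidazole, DMF, 0 °C → rt
Reagents that add atoms: tert-butyldimethylsilyl chloride, CC(C)(C)[Si](C)(C)Cl
Why: Silyl ether formation at the phenol (imidazole as base and nucleophilic catalyst) masks the acidic OH against the Grignard reagent and LDA used later; no stereocentre is involved.

Step 2
Reactants: 2 tert-butyl(4-allyl-2-methoxyphenoxy)dimethylsilane; 3 methyl acrylate (excess)
Product: 4 methyl (E)-4-[4-(tert-butyldimethylsilyloxy)-3-methoxyphenyl]but-2-enoate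
Conditions: second-generation Hoveyda–Grubbs catalyst (2 mol %), 1,4-benzoquinone (10 mol %), CH2Cl2, 40 °C
Reagents that add atoms: none
Why: Olefin cross-metathesis of a terminal allyl arene with an excess of an electron-poor acrylate, which barely homodimerises, should give the cross product as the thermodynamically preferred E-enoate; benzoquinone suppresses ruthenium-hydride migration of the allyl double bond.

Step 3
Reactants: 4 methyl (E)-4-[4-(tert-butyldimethylsilyloxy)-3-methoxyphenyl]but-2-enoate
Product: 5 methyl (R)-4-[4-(tert-butyldimethylsilyloxy)-3-methoxyphenyl]-3-methylbutanoate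
Conditions: MeMgBr, CuI (2 mol %), (R)-Tol-BINAP (3 mol %), t-BuOMe, −20 °C, slow addition of 4; aq. NH4Cl
Reagents that add atoms: methylmagnesium bromide, C[Mg]Br
Why: Copper-catalysed enantioselective conjugate addition of a Grignard reagent to an acyclic E-enoate, in which the chiral bisphosphine–copper methyl complex adds to one enantiotopic face of the β-carbon and so sets C4 as R under ligand control; low temperature and slow addition keep 1,2-addition and C7 deprotonation behind the catalysed 1,4-addition.

Step 4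
Reactants: 6 3-hydroxy-4,5-dimethoxybenzaldehyde
Product: 7 3-(tert-butyldimethylsilyloxy)-4,5-dimethoxybenzaldehyde
Conditions: TBSCl, imidazole, DMF, rt
Reagents that add atoms: tert-butyldimethylsilyl chloride, CC(C)(C)[Si](C)(C)Cl
Why: Phenol silylation as in step 1 removes the acidic proton that would quench the ester enolate in step 5.

Step 5
Reactants: 5 methyl (R)-4-[4-(tert-butyldimethylsilyloxy)-3-methoxyphenyl]-3-methylbutanoate; 7 3-(tert-butyldimethylsilyloxy)-4,5-dimethoxybenzaldehyde
Product: 9 methyl (3R)-2-{[3-(tert-butyldimethylsilyloxy)-4,5-dimethoxyphenyl](hydroxy)methyl}-4-[4-(tert-butyldimethylsilyloxy)-3-methoxyphenyl]-3-methylbutanoate (mixture of diastereomers at the two new centres), via lithium enolate 8 (not isolated)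
Conditions: LDA, THF, −78 °C; then 7, −78 °C; aq. NH4Cl
Reagents that add atoms: none
Why: Aldol addition of a lithium ester enolate to a non-enolisable aromatic aldehyde; the two new centres (C3 and the carbinol carbon, the future C6) may form as a mixture because both become sp2 in step 6, and C4 is not touched.

Step 6
Reactants: 9 methyl (3R)-2-{[3-(tert-butyldimethylsilyloxy)-4,5-dimethoxyphenyl](hydroxy)methyl}-4-[4-(tert-butyldimethylsilyloxy)-3-methoxyphenyl]-3-methylbutanoate
Product: 11 methyl (R,E)-2-[3-(tert-butyldimethylsilyloxy)-4,5-dimethoxybenzylidene]-4-[4-(tert-butyldimethylsilyloxy)-3-methoxyphenyl]-3-methylbutanoate, via mesylate 10 (not isolated)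
Conditions: MsCl, Et3N, CH2Cl2, 0 °C; then DBU, rt → 40 °C
Reagents that add atoms: none
Why: Sulfonylation followed by E1cB elimination through the ester enolate should funnel both diastereomers to the conjugated enoate with ring A trans to the ester (E), the arrangement that avoids the aryl/ester clash; C4–H is only allylic, its anion not being conjugated with the carbonyl, so the stereocentre should hold.

Step 7
Reactants: 11 methyl (R,E)-2-[3-(tert-butyldimethylsilyloxy)-4,5-dimethoxybenzylidene]-4-[4-(tert-butyldimethylsilyloxy)-3-methoxyphenyl]-3-methylbutanoate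
Product: 12 (R,E)-2-(3-hydroxy-4,5-dimethoxybenzylidene)-4-(4-hydroxy-3-methoxyphenyl)-3-methylbutanoic acid
Conditions: LiOH·H2O (excess), THF/MeOH/H2O, 50 °C, degassed; then 1 M HCl
Reagents that add atoms: lithium hydroxide, [Li+].[OH-]
Why: Saponification of the methyl ester, with hydroxide cleaving both aryl silyl ethers in the same operation; the carboxylate formed is inert to further base and neither C4 nor the alkene carries an acidifying group.

Step 8
Reactants: 12 (R,E)-2-(3-hydroxy-4,5-dimethoxybenzylidene)-4-(4-hydroxy-3-methoxyphenyl)-3-methylbutanoic acid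
Product: 14 (R,E)-2-(3-acetoxy-4,5-dimethoxybenzylidene)-4-(4-acetoxy-3-methoxyphenyl)-3-methylbutanoic acid, via mixed acetic anhydride 13 (not isolated)
Conditions: Ac2O, pyridine, DMAP (cat.), 0 °C → rt; then H2O/THF, rt
Reagents that add atoms: acetic anhydride, CC(=O)OC(C)=O
Why: DMAP-catalysed acetylation of both phenols; the carboxyl group is acetylated as well to the mixed anhydride, which the aqueous stir should hydrolyse at the less hindered acetyl carbonyl to return the free acid.

Step 9
Reactants: 14 (R,E)-2-(3-acetoxy-4,5-dimethoxybenzylidene)-4-(4-acetoxy-3-methoxyphenyl)-3-methylbutanoic acid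
Product: 15 (R,E)-3-(3-acetoxy-4,5-dimethoxybenzylidene)-4-(4-acetoxy-3-methoxybenzyl)dihydrofuran-2(3H)-one
Conditions: Pd(OAc)2 (10 mol %), N-acetyl-β-alanine (20 mol %), CsHCO3 (0.5 equiv), TBHP (decane solution, 2.5 equiv), HFIP, 60 °C
Reagents that add atoms: none
Why: Proposed new method: the carboxylate of 14 binds divalent palladium through one oxygen, ligand-assisted concerted metalation–deprotonation of a C5 methyl C–H bond gives a six-membered palladacycle (Pd–O1–C2–C3–C4–C5), TBHP oxidises it to tetravalent palladium, and C(sp3)–O reductive elimination, an internal SN2-type attack of the carboxylate oxygen on C5, forms C5–O1 and closes the five-membered lactone in a 5-exo-tet sense. The closest known reaction type is the palladium-catalysed carboxylate-directed β- and γ-C(sp3)–H lactonisation of saturated aliphatic acids with peroxide oxidants, which has not been shown on a 2-alkylidene acid. Here the sp2 carbon C3 holds the carboxylate and C4 in one plane, and allylic 1,3-strain keeps C4–H in that plane towards ring A, so the methyl group is turned towards the metal. No stereocentre is formed, C4 takes part in no bond change and the E-alkene is untouched, so the configuration from step 3 is carried through. The step needs selectivity for the primary C5–H over the secondary benzylic C7–H (also γ), which rests on the strong preference of this metalation for methyl groups; the cis vinylic C6–H can at most be palladated reversibly, because C–O elimination there would require an unsaturated four-membered lactone, and the ring A ortho hydrogens lie trans to the carboxylate and out of reach. The acetates lower the electron density of both arenes against electrophilic palladation and peroxide oxidation.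

Step 10
Reactants: 15 (R,E)-3-(3-acetoxy-4,5-dimethoxybenzylidene)-4-(4-acetoxy-3-methoxybenzyl)dihydrofuran-2(3H)-one
Product: 16 (R,E)-3-(3-hydroxy-4,5-dimethoxybenzylidene)-4-(4-hydroxy-3-methoxybenzyl)dihydrofuran-2(3H)-one (CNP0187799.1)
Conditions: K2CO3 (0.5 equiv), MeOH, 0 °C → rt; then dilute HCl
Reagents that add atoms: none
Why: Base-catalysed transesterification of the aryl acetates, which are far better acyl donors than the conjugated lactone; any lactone opened to the hydroxy methyl ester should re-close on acidification, and C4 and the E-alkene are not affected.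

**Compound list**

1 | eugenol | C=CCc1ccc(O)c(OC)c1 | starting material
2 | tert-butyl(4-allyl-2-methoxyphenoxy)dimethylsilane | C=CCc1ccc(O[Si](C)(C)C(C)(C)C)c(OC)c1 | intermediate
3 | methyl acrylate | C=CC(=O)OC | starting material
4 | methyl (E)-4-[4-(tert-butyldimethylsilyloxy)-3-methoxyphenyl]but-2-enoate | COC(=O)/C=C/Cc1ccc(O[Si](C)(C)C(C)(C)C)c(OC)c1 | intermediate
5 | methyl (R)-4-[4-(tert-butyldimethylsilyloxy)-3-methoxyphenyl]-3-methylbutanoate | COC(=O)C[C@H](C)Cc1ccc(O[Si](C)(C)C(C)(C)C)c(OC)c1 | intermediate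
6 | 3-hydroxy-4,5-dimethoxybenzaldehyde | COc1cc(C=O)cc(O)c1OC | starting material
7 | 3-(tert-butyldimethylsilyloxy)-4,5-dimethoxybenzaldehyde | COc1cc(C=O)cc(O[Si](C)(C)C(C)(C)C)c1OC | intermediate
8 | lithium enolate of 5 | COC(O[Li])=C[C@H](C)Cc1ccc(O[Si](C)(C)C(C)(C)C)c(OC)c1 | intermediate (not isolated)
9 | methyl (3R)-2-{[3-(tert-butyldimethylsilyloxy)-4,5-dimethoxyphenyl](hydroxy)methyl}-4-[4-(tert-butyldimethylsilyloxy)-3-methoxyphenyl]-3-methylbutanoate | COC(=O)C(C(O)c1cc(O[Si](C)(C)C(C)(C)C)c(OC)c(OC)c1)[C@H](C)Cc1ccc(O[Si](C)(C)C(C)(C)C)c(OC)c1 | intermediate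
10 | methanesulfonate of 9 | COC(=O)C(C(OS(C)(=O)=O)c1cc(O[Si](C)(C)C(C)(C)C)c(OC)c(OC)c1)[C@H](C)Cc1ccc(O[Si](C)(C)C(C)(C)C)c(OC)c1 | intermediate (not isolated)
11 | methyl (R,E)-2-[3-(tert-butyldimethylsilyloxy)-4,5-dimethoxybenzylidene]-4-[4-(tert-butyldimethylsilyloxy)-3-methoxyphenyl]-3-methylbutanoate | COC(=O)/C(=C/c1cc(O[Si](C)(C)C(C)(C)C)c(OC)c(OC)c1)[C@H](C)Cc1ccc(O[Si](C)(C)C(C)(C)C)c(OC)c1 | intermediate
12 | (R,E)-2-(3-hydroxy-4,5-dimethoxybenzylidene)-4-(4-hydroxy-3-methoxyphenyl)-3-methylbutanoic acid | OC(=O)/C(=C/c1cc(O)c(OC)c(OC)c1)[C@H](C)Cc1ccc(O)c(OC)c1 | intermediate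
13 | mixed acetic anhydride of 14 | CC(=O)OC(=O)/C(=C/c1cc(OC(C)=O)c(OC)c(OC)c1)[C@H](C)Cc1ccc(OC(C)=O)c(OC)c1 | intermediate (not isolated)
14 | (R,E)-2-(3-acetoxy-4,5-dimethoxybenzylidene)-4-(4-acetoxy-3-methoxyphenyl)-3-methylbutanoic acid | OC(=O)/C(=C/c1cc(OC(C)=O)c(OC)c(OC)c1)[C@H](C)Cc1ccc(OC(C)=O)c(OC)c1 | intermediate
15 | (R,E)-3-(3-acetoxy-4,5-dimethoxybenzylidene)-4-(4-acetoxy-3-methoxybenzyl)dihydrofuran-2(3H)-one | CC(=O)Oc1ccc(C[C@H]2COC(=O)/C2=C/c2cc(OC(C)=O)c(OC)c(OC)c2)cc1OC | intermediate
16 | (R,E)-3-(3-hydroxy-4,5-dimethoxybenzylidene)-4-(4-hydroxy-3-methoxybenzyl)dihydrofuran-2(3H)-one | COc1cc(C[C@H]2COC(=O)/C2=C/c2cc(O)c(OC)c(OC)c2)ccc1O | target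

**Count**

Total steps: 10. Longest linear sequence: 9 steps (steps 1, 2, 3, 5, 6, 7, 8, 9, 10, from eugenol 1 to 16); step 4 is the one-step side branch for the ring A aldehyde.

**Steps most likely to fail**

1. Step 9 (the proposed new method). The metalation may take place at the benzylic C7–H or the vinylic C6–H instead of the methyl group, the palladacycle may lose a β-hydride towards C4 before it is oxidised, or the peroxide may attack the electron-rich rings. The fallback uses known chemistry only, brings C5 in already oxygenated and makes the lactone before the arylidene; it sets out from 2 and returns to the route at 16.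
   - Hydroboration–oxidation of 2 (9-BBN, THF; then NaBO3·4H2O) gives 3-[4-(tert-butyldimethylsilyloxy)-3-methoxyphenyl]propan-1-ol F1. TEMPO with PhI(OAc)2 in aqueous MeCN oxidises it to 3-[4-(tert-butyldimethylsilyloxy)-3-methoxyphenyl]propanoic acid F2.
   - DCC/DMAP coupling with (S)-4-benzyloxazolidin-2-one gives (S)-4-benzyl-3-{3-[4-(tert-butyldimethylsilyloxy)-3-methoxyphenyl]propanoyl}oxazolidin-2-one F3.
   - Evans alkylation (NaHMDS, THF, −78 °C; tert-butyl bromoacetate), on the enolate face away from the benzyl group, gives tert-butyl (R)-4-[(S)-4-benzyl-2-oxooxazolidin-3-yl]-3-[4-(tert-butyldimethylsilyloxy)-3-methoxybenzyl]-4-oxobutanoate F4.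
   - LiBH4 (THF/MeOH, 0 °C) reduces the imide carbonyl, the future C5, and releases the auxiliary to give tert-butyl (R)-4-[4-(tert-butyldimethylsilyloxy)-3-methoxyphenyl]-3-(hydroxymethyl)butanoate F5. Catalytic TsOH in warm toluene closes (R)-4-[4-(tert-butyldimethylsilyloxy)-3-methoxybenzyl]dihydrofuran-2(3H)-one F6.
   - Aldol addition of its lithium enolate (LDA, THF, −78 °C) to 7 gives (4R)-3-{[3-(tert-butyldimethylsilyloxy)-4,5-dimethoxyphenyl](hydroxy)methyl}-4-[4-(tert-butyldimethylsilyloxy)-3-methoxybenzyl]dihydrofuran-2(3H)-one F7.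
   - MsCl/Et3N converts it into the methanesulfonate of that aldol lactone F8, and DBU eliminates to (R,E)-3-[3-(tert-butyldimethylsilyloxy)-4,5-dimethoxybenzylidene]-4-[4-(tert-butyldimethylsilyloxy)-3-methoxybenzyl]dihydrofuran-2(3H)-one F9. TBAF buffered with AcOH in THF then removes both silyl groups to give 16.

2. Step 3. The Grignard reagent may deprotonate the doubly activated C7 (benzylic and γ to the ester), with migration of the double bond into conjugation with ring B, or the facial selectivity may be too low or of the wrong sense. The fallback sets the stereocentre on the terminal alkene of 2, before any acidic C7–H next to an enoate exists; it sets out from 2 and returns at 5.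
   - Zirconium-catalysed asymmetric carboalumination of 2 (Me3Al, (−)-bis(1-neomenthylindenyl)zirconium dichloride, CH2Cl2; then O2) gives (R)-3-[4-(tert-butyldimethylsilyloxy)-3-methoxyphenyl]-2-methylpropan-1-ol F10. Its enantiomeric purity can be raised if needed by lipase-catalysed acetylation.
   - Appel iodination (I2, PPh3, imidazole) gives (R)-tert-butyl[4-(3-iodo-2-methylpropyl)-2-methoxyphenoxy]dimethylsilane F11.
   - Iodine–lithium exchange (t-BuLi, Et2O, −78 °C) and trapping with CO2 give (R)-4-[4-(tert-butyldimethylsilyloxy)-3-methoxyphenyl]-3-methylbutanoic acid F12. Methylation (MeI, K2CO3, DMF) gives 5.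

3. Step 6. The elimination may give poor control of the alkene geometry, or the β-sulfonyloxy ester may undergo retro-aldol cleavage under base.

**Further compounds**

F1 | step 9 | 3-[4-(tert-butyldimethylsilyloxy)-3-methoxyphenyl]propan-1-ol | OCCCc1ccc(O[Si](C)(C)C(C)(C)C)c(OC)c1
F2 | step 9 | 3-[4-(tert-butyldimethylsilyloxy)-3-methoxyphenyl]propanoic acid | OC(=O)CCc1ccc(O[Si](C)(C)C(C)(C)C)c(OC)c1
F3 | step 9 | (S)-4-benzyl-3-{3-[4-(tert-butyldimethylsilyloxy)-3-methoxyphenyl]propanoyl}oxazolidin-2-one | O=C(CCc1ccc(O[Si](C)(C)C(C)(C)C)c(OC)c1)N1[C@@H](Cc2ccccc2)COC1=O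
F4 | step 9 | tert-butyl (R)-4-[(S)-4-benzyl-2-oxooxazolidin-3-yl]-3-[4-(tert-butyldimethylsilyloxy)-3-methoxybenzyl]-4-oxobutanoate | CC(C)(C)OC(=O)C[C@@H](Cc1ccc(O[Si](C)(C)C(C)(C)C)c(OC)c1)C(=O)N1[C@@H](Cc2ccccc2)COC1=O
F5 | step 9 | tert-butyl (R)-4-[4-(tert-butyldimethylsilyloxy)-3-methoxyphenyl]-3-(hydroxymethyl)butanoate | CC(C)(C)OC(=O)C[C@@H](Cc1ccc(O[Si](C)(C)C(C)(C)C)c(OC)c1)CO
F6 | step 9 | (R)-4-[4-(tert-butyldimethylsilyloxy)-3-methoxybenzyl]dihydrofuran-2(3H)-one | O=C1C[C@@H](Cc2ccc(O[Si](C)(C)C(C)(C)C)c(OC)c2)CO1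
F7 | step 9 | (4R)-3-{[3-(tert-butyldimethylsilyloxy)-4,5-dimethoxyphenyl](hydroxy)methyl}-4-[4-(tert-butyldimethylsilyloxy)-3-methoxybenzyl]dihydrofuran-2(3H)-one | O=C1OC[C@H](Cc2ccc(O[Si](C)(C)C(C)(C)C)c(OC)c2)C1C(O)c1cc(O[Si](C)(C)C(C)(C)C)c(OC)c(OC)c1
F8 | step 9 | methanesulfonate of the aldol lactone F7 | O=C1OC[C@H](Cc2ccc(O[Si](C)(C)C(C)(C)C)c(OC)c2)C1C(OS(C)(=O)=O)c1cc(O[Si](C)(C)C(C)(C)C)c(OC)c(OC)c1
F9 | step 9 | (R,E)-3-[3-(tert-butyldimethylsilyloxy)-4,5-dimethoxybenzylidene]-4-[4-(tert-butyldimethylsilyloxy)-3-methoxybenzyl]dihydrofuran-2(3H)-one | COc1cc(C[C@H]2COC(=O)/C2=C/c2cc(O[Si](C)(C)C(C)(C)C)c(OC)c(OC)c2)ccc1O[Si](C)(C)C(C)(C)C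
F10 | step 3 | (R)-3-[4-(tert-butyldimethylsilyloxy)-3-methoxyphenyl]-2-methylpropan-1-ol | OC[C@H](C)Cc1ccc(O[Si](C)(C)C(C)(C)C)c(OC)c1
F11 | step 3 | (R)-tert-butyl[4-(3-iodo-2-methylpropyl)-2-methoxyphenoxy]dimethylsilane | IC[C@H](C)Cc1ccc(O[Si](C)(C)C(C)(C)C)c(OC)c1
F12 | step 3 | (R)-4-[4-(tert-butyldimethylsilyloxy)-3-methoxyphenyl]-3-methylbutanoic acid | OC(=O)C[C@H](C)Cc1ccc(O[Si](C)(C)C(C)(C)C)c(OC)c1
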